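Compound numbers used throughout are those of the steps and of the compound list below.

## Analysis of the target

Leprolomin (23) is a diaryl ether joining two acetophenone-type benzene rings and contains no stereocentre. Ring A is numbered C1 (OMe), C2 (H), C3 (ether O), C4 (acetyl), C5 (OH), C6 (Me), and ring B is numbered C1' (ether O), C2' (OH), C3' (Me), C4' (OMe), C5' (acetyl), C6' (OH). Ring A is thus pentasubstituted and ring B hexasubstituted, and neither ring has a symmetry element that would simplify the placing of its substituents. The sensitive groups are three free phenols on electron-rich rings, which are open to oxidation once deprotonated, and the C4' methoxy group, which lies ortho to a ketone and is therefore labile towards strong Lewis acids. The main difficulty is the ether oxygen: it is flanked by C2'–OH and C6'–OH on ring B and by the C4 acetyl on ring A, so a coupling of two finished rings would have to join a di-ortho-substituted, oxidation-prone phenol to a hindered arene. The strategy rests on ring A: the contiguous C5 hydroxyl, C6 methyl and C1 methoxy are what a ketene carbon and the two alkyne carbons of 1-methoxypropyne (10) leave behind, and C2–C3–C4 with the aryloxy group on C3 is what remains of a vinylketene. Ring A can therefore be grown onto the ether oxygen by benzannulation of a 3-aryloxycyclobutenone. Both acetyl groups sit ortho to a phenol and can be added last by acyl migration from oxygen to carbon.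

## Retrosynthetic reasoning

23 back to 21. The bonds cut first are C4–C(acyl) on ring A and C5'–C(acyl) on ring B. Each acetyl is ortho to a phenol, so both trace back to O-acetyl groups on O5 and O6' that migrate under a Lewis acid (Fries rearrangement); the chelate 22 is the form in which the rearranged product is expected to sit before release. Cutting here keeps two enolisable, reducible ketones out of the hydrogenolysis and out of the thermal ring-forming step. The forward reaction must deliver the ring A acetyl to C4 and not to C2. C4 is the only open carbon ortho to O5, and ortho delivery is rewarded by chelation. On ring B, C5' is the only unsubstituted carbon.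

21 back to 20 and 19. These are changes of protecting group only. The benzyl ethers on O2' and O6' survive heat, base and peracid and are removed under neutral conditions, and peracetylation of triol 20 supplies exactly three acetyl groups, which limits over-acylation.

19 back to 14 and 10 (key disconnection). Ring A is opened at C5–C6 and C1–C2, and the C4–C5 link is traced back to the cyclobutenone. Cutting the ring here rather than at the C3–O ether bond avoids a cross-coupling at the most hindered position of the molecule, since the aryloxy group rides into the new ring on C3. The forward reaction must join the ketene carbon of vinylketene 15 to the methyl-bearing carbon of 10, so that methyl ends up at C6 next to the new C5 hydroxyl and methoxy at C1. The cascade then runs through 16, 17 and 18 to the phenol.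

14 back to 7 and 12. The vinyl C–O bond is cut. The phenol oxygen of 7 is joined to a small, unhindered sp2 carbon by addition–elimination at the vinylogous acid chloride 13, which is generated from dione 12. The two ortho benzyloxy groups of 7 are not in the way of this reaction, though they would be in an aryl–aryl ether coupling.

12 back to 11, and 10 back to 8. Dione 12 is the hydrolysis product of the commercial vinylogous ester 11. Alkyne 10 comes from chloroacetal 8 by base-induced elimination to the metal acetylide 9 and C-methylation in the same flask. A methyl ynol ether is chosen because it has no β-hydrogen on the alkoxy group and so cannot fragment by retro-ene reaction when heated.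

7 back to 5. The C1'–O bond is traced to a C1'–CHO bond through aryl formate 6 (Baeyer–Villiger oxidation of an electron-rich aldehyde, then cleavage of the formate). The formyl group thus serves twice: it is the handle for the fourth oxygen of ring B, and before that it differentiates the three hydroxyls.

5 back to 4, 3 and 1. The benzyl groups of 5 go onto the two hydroxyls that are hydrogen-bonded to the aldehyde. The methyl group of 4 goes onto the one hydroxyl para to the aldehyde, which is the most acidic and is not chelated. Aldehyde 3 comes from formylation of 1 through iminium salt 2; the two open ring positions of 1 are equivalent, so only one mono-aldehyde can form.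

## Alternatives that were turned down

Alternative 1: Ring B would be cut at C1'–C2' and C5'–C6' and built onto the ether oxygen. The ester enolate of the ring A aryloxyacetate A1 would acylate the lactone carbonyl of pyranone A2, the ring would open, and the released methyl ketone enolate would close onto the ester to give A3 with ring B complete.
- For: one operation would deliver the hexasubstituted ring with its acetyl, both hydroxyls, methyl and methoxy in mapped positions. On this point it is stronger than the chosen route, which adds the ring B acetyl later.
- Against: carbanions normally attack 2-pyranones at C6 and not at the lactone carbonyl, and in A2 that carbonyl is a vinylogous carbonate further deactivated by the 4-methoxy donor. The 6-methyl group of A2 is an acidic vinylogous position that can simply quench the enolate of A1, which is itself prone to self-condensation.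
- Step economy: A1 needs a ring A with three differently masked oxygens made separately, and A3 still lacks the C4 acetyl, so the late ortho-acylation of ring A is not avoided.
- Comparison: the chosen strategy forms its ring through the innate polarity of a ketene and an ynol ether, without base, and ring A emerges with its three oxygens already differentiated.

Alternative 2: Ring B would be cut at C6'–C1' and C4'–C5'. A Diels–Alder reaction of the aryloxy silyloxy ketene acetal diene A4 with the boryl ynone A5, followed by elimination of one acetal methoxy group and desilylation, would give A6, in which a pinacol boronate marks the future C6' oxygen.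
- For: the polarised diene should fix the regiochemistry, the ring B acetyl arrives in place, and the approach is convergent. It matches or exceeds the chosen route in regiocontrol on ring B.
- Against: A4 carries four heteroatom substituents and a fully substituted terminus. Making it needs a regiodefined silyl enol ether next to a ketene acetal, and it would be very labile to moisture. A5 is a weakly activated dienophile, and the crowded boronate of A6, between the aryloxy group and the acetyl, invites protodeboronation before it can be oxidised.
- Step economy: the oxidation of boron is an added step, ring A must still be prepared and differentiated beforehand, and its C4 acetyl is still missing.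
- Comparison: the chosen strategy uses stable, simple partners (14 and 10) and needs no placeholder atom.

Alternative 3: Ring A would be cut at C2–C3 and C4–C5. A Diels–Alder reaction between the bis-silyl ketene acetal diene A7 and the ring B aryloxy ynone A8, followed by loss of a silanol and desilylation, would give A9 with ring A complete.
- For: the C4 acetyl is delivered with unambiguous regiochemistry. On this point it is clearly stronger than the chosen route, which depends on ortho selectivity in a Fries rearrangement on ring A.
- Against: A8 is an ynol ether conjugated to a ketone. It is hydrolytically fragile and has to be made from the hindered phenol 7 by way of an aryl ethynyl ether and its acylation. Its aryloxy donor lowers the electrophilicity of exactly the carbon that the nucleophilic diene terminus must attack. A7 is a highly moisture-sensitive bis-silyl ketene acetal whose preparation involves γ-deprotonation of an unsaturated acid derivative.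
- Step economy: the count is similar to that of the chosen route, and ring B would still need a separate acylation at C5'.
- Comparison: the chosen strategy gives up the built-in acetyl in exchange for a neutral, reagent-free ring construction from robust partners. It recovers the acetyl regiochemistry through chelation control, with an ortho-specific formylation sequence held in reserve.

Key step: step 8

Assumption: in step 11 the rearranged ketones are taken to be held as difluoroboron chelates (22) until the acidic methanolysis, as is usual for o-hydroxyaryl ketones formed in BF3·OEt2.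

## Route

Step 1
Reactants: 1 2-methylphloroglucinol (2-methylbenzene-1,3,5-triol)
Product: 3 2,4,6-trihydroxy-3-methylbenzaldehyde, via aryl iminium chloride 2 (not isolated)
Conditions: POCl3, DMF, EtOAc, 0 °C → rt; then H2O, 50 °C
Reagents that add atoms: N,N-dimethylformamide, CN(C)C=O; water, O
Why: Vilsmeier–Haack formylation of a phloroglucinol; the two open ring positions of 1 are equivalent by symmetry, so a single mono-aldehyde should form, and the iminium group of 2 deactivates the ring against a second attack before water hydrolyses it.

Step 2
Reactants: 3 2,4,6-trihydroxy-3-methylbenzaldehyde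
Product: 4 2,6-dihydroxy-4-methoxy-3-methylbenzaldehyde
Conditions: MeI (1.05 equiv), K2CO3 (1.0 equiv), acetone, 0 °C → rt
Reagents that add atoms: methyl iodide, CI
Why: Williamson O-methylation under base-limited conditions; the C4' hydroxyl para to the aldehyde is the most acidic (vinylogous acid) and the only one not held in a hydrogen bond to the carbonyl, so it should be ionised and alkylated first.

Step 3
Reactants: 4 2,6-dihydroxy-4-methoxy-3-methylbenzaldehyde
Product: 5 2,6-bis(benzyloxy)-4-methoxy-3-methylbenzaldehyde
Conditions: BnBr (2.5 equiv), K2CO3, DMF, 70 °C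
Reagents that add atoms: benzyl bromide, BrCc1ccccc1
Why: Williamson benzylation; the two chelated ortho hydroxyls need the more forcing conditions (dipolar solvent, heat, excess halide), and no other nucleophilic site remains.

Step 4
Reactants: 5 2,6-bis(benzyloxy)-4-methoxy-3-methylbenzaldehyde
Product: 7 2,6-bis(benzyloxy)-4-methoxy-3-methylphenol, via aryl formate 6 (not isolated)
Conditions: mCPBA, CH2Cl2, 0 °C → rt; then K2CO3 (cat.), MeOH, rt
Reagents that add atoms: 3-chloroperoxybenzoic acid, OOC(=O)c1cccc(Cl)c1
Why: Baeyer–Villiger (Dakin-type) oxidation of a benzaldehyde whose three alkoxy donors make the aryl group migrate in preference to hydrogen; the formate 6 shields the electron-rich phenol from the peracid and is then cleaved by methanolysis.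

Step 5
Reactants: 8 2-chloro-1,1-dimethoxyethane
Product: 10 1-methoxypropyne, via sodium methoxyacetylide 9 (not isolated)
Conditions: NaNH2 (3 equiv), liq. NH3, −33 °C; then MeI (1.2 equiv), −33 °C; fractional distillation
Reagents that add atoms: methyl iodide, CI
Why: Double elimination (loss of hydrogen chloride and of methanol) from the chloroacetal with sodium amide gives the metal alkoxyacetylide, which is C-alkylated in the same flask; this is the standard alkylation of a sodium acetylide in liquid ammonia.

Step 6
Reactants: 11 3-ethoxycyclobut-2-en-1-one
Product: 12 cyclobutane-1,3-dione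
Conditions: 1 M HCl (aq), 0 °C → rt
Reagents that add atoms: water, O
Why: Acid hydrolysis of a vinylogous ester: water adds at the β-carbon and ethanol leaves.

Step 7
Reactants: 12 cyclobutane-1,3-dione; 7 2,6-bis(benzyloxy)-4-methoxy-3-methylphenol
Product: 14 3-[2,6-bis(benzyloxy)-4-methoxy-3-methylphenoxy]cyclobut-2-en-1-one, via 3-chlorocyclobut-2-en-1-one 13 (not isolated)
Conditions: (COCl)2 (1.0 equiv), DMF (cat.), CH2Cl2, 0 °C; then 7, Et3N (2.2 equiv), CH2Cl2, 0 °C → rt
Reagents that add atoms: none
Why: Vilsmeier-type chlorination of the enol form of the 1,3-dione gives the vinylogous acid chloride 13, and the phenoxide of 7 then replaces chloride by conjugate addition–elimination. The attacked carbon is a small unhindered sp2 centre, so the two ortho benzyloxy groups of 7 are tolerated, and O-attack is the only option because every ortho and para carbon of 7 is substituted.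

Step 8
Reactants: 14 3-[2,6-bis(benzyloxy)-4-methoxy-3-methylphenoxy]cyclobut-2-en-1-one; 10 1-methoxypropyne
Product: 19 5-[2,6-bis(benzyloxy)-4-methoxy-3-methylphenoxy]-3-methoxy-2-methylphenol, via vinylketene 15 (not isolated), via vinylcyclobutenone 16 (not isolated), via dienylketene 17 (not isolated), via cyclohexadienone 18 (not isolated)
Conditions: 10 (2 equiv), toluene (degassed), sealed tube, 110 °C then 150 °C
Reagents that add atoms: none
Why: Heating opens 14 by 4π electrocyclic cleavage of its C(=O)–CH2 bond to vinylketene 15, whose electrophilic ketene carbon is attacked by the methyl-bearing carbon of ynol ether 10 in a regiospecific [2+2] cycloaddition that gives vinylcyclobutenone 16 and forms the bonds C5–C6 and C1–C2. A second 4π opening gives dienylketene 17, and the isomer with ketene and vinyl cis closes ring A, a six-membered carbocycle, by 6π electrocyclisation that re-forms the C4–C5 link; the resulting dienone 18 tautomerises irreversibly to phenol 19. This is the Danheiser benzannulation of a cyclobutenone with an alkoxyalkyne, a known route to resorcinol monoethers. No stereocentre is present in 19, and the one in 16 is transient. The only selectivity needed is the orientation of the ketene–alkyne union, and it is secured by the polarisation of the ynol ether, whose oxygen makes the methyl-bearing carbon the nucleophilic one, so that methyl ends up next to the new hydroxyl and methoxy meta to it. The methyl ynol ether cannot lose an alkene by retro-ene reaction at these temperatures, as an ethyl ynol ether could. Because 14 is a vinylogous ester, its ring opening should be slower than that of alkyl cyclobutenones, hence the higher final temperature; should part of 19 be captured as an aryl ester by 15, brief treatment of the crude product with K2CO3 in methanol would release it.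

Step 9
Reactants: 19 5-[2,6-bis(benzyloxy)-4-methoxy-3-methylphenoxy]-3-methoxy-2-methylphenol
Product: 20 2-(3-hydroxy-5-methoxy-4-methylphenoxy)-5-methoxy-4-methylbenzene-1,3-diol
Conditions: H2 (1 atm), Pd/C, EtOAc–MeOH, rt
Reagents that add atoms: none
Why: Catalytic hydrogenolysis of the two benzyl ethers; the diaryl ether, the methyl ethers and the arenes should be untouched under these conditions.

Step 10
Reactants: 20 2-(3-hydroxy-5-methoxy-4-methylphenoxy)-5-methoxy-4-methylbenzene-1,3-diol
Product: 21 2-[3-(acetyloxy)-5-methoxy-4-methylphenoxy]-5-methoxy-4-methyl-1,3-phenylene diacetate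
Conditions: Ac2O, pyridine, DMAP (cat.), CH2Cl2, rt
Reagents that add atoms: acetic anhydride, CC(=O)OC(C)=O
Why: DMAP-catalysed O-acetylation of all three phenols; it protects the oxidation-prone triol at once and loads exactly three acetyl groups for the rearrangement.

Step 11
Reactants: 21 2-[3-(acetyloxy)-5-methoxy-4-methylphenoxy]-5-methoxy-4-methyl-1,3-phenylene diacetate
Product: 23 leprolomin, via bis(difluoroboron) chelate 22 (not isolated)
Conditions: BF3·OEt2 (excess), PhCl, 90 °C; then HCl, MeOH–H2O, 60 °C
Reagents that add atoms: none
Why: Double Lewis-acid Fries rearrangement: on ring A the acetyl from O5 goes to C4, the only open ortho carbon, and the six-membered difluoroboron chelate formed there is what favours C4 over the para carbon C2, while on ring B C5' is the only unsubstituted carbon. BF3·OEt2 is chosen because it should leave the methyl ethers intact, including the C4' methoxy next to the new ketone. Acidic methanolysis then breaks the chelates of 22 and removes the remaining 2'-O-acetyl group without exposing the polyphenol to base and air.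

## Compound list

1 | 2-methylphloroglucinol (2-methylbenzene-1,3,5-triol) | Cc1c(O)cc(O)cc1O | starting material
2 | [(2,4,6-trihydroxy-3-methylphenyl)methylidene]dimethyliminium chloride | C[N+](C)=Cc1c(O)cc(O)c(C)c1O.[Cl-] | intermediate (not isolated)
3 | 2,4,6-trihydroxy-3-methylbenzaldehyde | O=Cc1c(O)cc(O)c(C)c1O | intermediate
4 | 2,6-dihydroxy-4-methoxy-3-methylbenzaldehyde | O=Cc1c(O)cc(OC)c(C)c1O | intermediate
5 | 2,6-bis(benzyloxy)-4-methoxy-3-methylbenzaldehyde | O=Cc1c(OCc2ccccc2)cc(OC)c(C)c1OCc1ccccc1 | intermediate
6 | 2,6-bis(benzyloxy)-4-methoxy-3-methylphenyl formate | O=COc1c(OCc2ccccc2)cc(OC)c(C)c1OCc1ccccc1 | intermediate (not isolated)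
7 | 2,6-bis(benzyloxy)-4-methoxy-3-methylphenol | Oc1c(OCc2ccccc2)cc(OC)c(C)c1OCc1ccccc1 | intermediate
8 | 2-chloro-1,1-dimethoxyethane | COC(CCl)OC | starting material
9 | sodium methoxyacetylide | [Na+].[C-]#COC | intermediate (not isolated)
10 | 1-methoxypropyne | CC#COC | intermediate
11 | 3-ethoxycyclobut-2-en-1-one | CCOC1=CC(=O)C1 | starting material
12 | cyclobutane-1,3-dione | O=C1CC(=O)C1 | intermediate
13 | 3-chlorocyclobut-2-en-1-one | O=C1C=C(Cl)C1 | intermediate (not isolated)
14 | 3-[2,6-bis(benzyloxy)-4-methoxy-3-methylphenoxy]cyclobut-2-en-1-one | O=C1C=C(Oc2c(OCc3ccccc3)c(C)c(OC)cc2OCc2ccccc2)C1 | intermediate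
15 | 3-[2,6-bis(benzyloxy)-4-methoxy-3-methylphenoxy]buta-1,3-dien-1-one (vinylketene) | C=C(C=C=O)Oc1c(OCc2ccccc2)c(C)c(OC)cc1OCc1ccccc1 | intermediate (not isolated)
16 | 4-{1-[2,6-bis(benzyloxy)-4-methoxy-3-methylphenoxy]ethenyl}-3-methoxy-2-methylcyclobut-2-en-1-one (racemic, transient) | COC1=C(C)C(=O)C1C(=C)Oc1c(OCc2ccccc2)c(C)c(OC)cc1OCc1ccccc1 | intermediate (not isolated)
17 | (3E)-5-[2,6-bis(benzyloxy)-4-methoxy-3-methylphenoxy]-3-methoxy-2-methylhexa-1,3,5-trien-1-one (ketene and vinyl cis) | O=C=C(C)/C(OC)=C\C(=C)Oc1c(OCc2ccccc2)c(C)c(OC)cc1OCc1ccccc1 | intermediate (not isolated)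
18 | 5-[2,6-bis(benzyloxy)-4-methoxy-3-methylphenoxy]-3-methoxy-2-methylcyclohexa-2,4-dien-1-one | COC1=C(C)C(=O)CC(Oc2c(OCc3ccccc3)c(C)c(OC)cc2OCc2ccccc2)=C1 | intermediate (not isolated)
19 | 5-[2,6-bis(benzyloxy)-4-methoxy-3-methylphenoxy]-3-methoxy-2-methylphenol | COc1cc(Oc2c(OCc3ccccc3)c(C)c(OC)cc2OCc2ccccc2)cc(O)c1C | intermediate
20 | 2-(3-hydroxy-5-methoxy-4-methylphenoxy)-5-methoxy-4-methylbenzene-1,3-diol | COc1cc(Oc2c(O)c(C)c(OC)cc2O)cc(O)c1C | intermediate
21 | 2-[3-(acetyloxy)-5-methoxy-4-methylphenoxy]-5-methoxy-4-methyl-1,3-phenylene diacetate | COc1cc(Oc2c(OC(C)=O)c(C)c(OC)cc2OC(C)=O)cc(OC(C)=O)c1C | intermediate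
22 | 2'-O-acetylleprolomin bis(difluoroboron) chelate (one BF2 bridging O5 and the C4 acetyl oxygen, one bridging O6' and the C5' acetyl oxygen) | COc1cc(Oc2c(OC(C)=O)c(C)c(OC)c3c2O[B-](F)(F)[O+]=C3C)c2c(c1C)O[B-](F)(F)[O+]=C2C | intermediate (not isolated)
23 | leprolomin, 1-[6-(3-acetyl-2,6-dihydroxy-4-methoxy-5-methylphenoxy)-2-hydroxy-4-methoxy-3-methylphenyl]ethan-1-one | COc1cc(Oc2c(O)c(C)c(OC)c(C(C)=O)c2O)c(C(C)=O)c(O)c1C | target

## Step count and least certain steps

Total step count: 11. Longest linear sequence: 9 steps (steps 1, 2, 3, 4, 7, 8, 9, 10 and 11, from 1). Steps 5 and 6 are single-step branches.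

**Step 8 (key step).** The most likely failure is slow ring opening of 14. Its enone is stabilised as a vinylogous ester, so the first electrocyclic step needs more heat than with alkyl cyclobutenones. At that temperature the ynol ether may oligomerise or add to the phenol as it forms, and the vinylketene may dimerise or be trapped by the product.

The fallback gives up the pericyclic construction and makes the ether bond by copper-catalysed Ullmann coupling. It sets out from phenol 7 and comes back to the route at 19. Commercial 3-methoxy-2-methylphenol would be protected with MOMCl and iPr2NEt as 1-methoxy-3-(methoxymethoxy)-2-methylbenzene F1. Iridium-catalysed C–H borylation ([Ir(OMe)(cod)]2, 4,4'-di-tert-butyl-2,2'-bipyridine, B2pin2) is steered by sterics to the one ring C–H without an ortho neighbour and should give 2-[3-methoxy-5-(methoxymethoxy)-4-methylphenyl]-4,4,5,5-tetramethyl-1,3,2-dioxaborolane F2. CuBr2 in aqueous methanol would convert this into 5-bromo-1-methoxy-3-(methoxymethoxy)-2-methylbenzene F3. Coupling of F3 with 7 under CuI, picolinic acid and K3PO4 in DMSO, conditions suited to di-ortho-substituted phenols, should give 1,3-bis(benzyloxy)-5-methoxy-2-[3-methoxy-5-(methoxymethoxy)-4-methylphenoxy]-4-methylbenzene F4. HCl in methanol then removes the methoxymethyl group to give 19.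

**Step 7.** The vinylogous acid chloride 13 may oligomerise or be hydrolysed back to 12 before the phenoxide reaches it, because a strained β-chloro enone is a strong electrophile and carries its own enolisable positions.

The fallback builds the cyclobutenone by ketene–alkyne cycloaddition. It sets out from 7 and comes back at 14. Phenol 7 with KH and trichloroethylene in THF should give 1,3-bis(benzyloxy)-2-[(E)-1,2-dichloroethenoxy]-5-methoxy-4-methylbenzene F5. n-BuLi (2.2 equiv) at −78 °C followed by a methanol quench would give the aryl ethynyl ether 1,3-bis(benzyloxy)-2-(ethynyloxy)-5-methoxy-4-methylbenzene F6. Dichloroketene, generated from trichloroacetyl chloride and Zn–Cu couple, adds with its carbonyl carbon to the terminal alkyne carbon and should give 3-[2,6-bis(benzyloxy)-4-methoxy-3-methylphenoxy]-4,4-dichlorocyclobut-2-en-1-one F7. Zn dust in acetic acid with TMEDA then removes both chlorines to give 14.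

**Step 11.** Acyl delivery on ring A may go to the para carbon C2 or scramble between molecules, because C2 is activated by the same three oxygens as C4 and a BF3-promoted Fries rearrangement can proceed through free acylium species. Partial loss of the C4' methyl ether is a lesser risk.

The fallback installs the two acetyl groups one after the other, the first by a strictly ortho-selective reaction. It sets out from 19 and comes back at 23. Magnesium-mediated ortho-formylation of 19 (MgCl2, Et3N, paraformaldehyde, MeCN, reflux) can only reach C4 and should give 6-[2,6-bis(benzyloxy)-4-methoxy-3-methylphenoxy]-2-hydroxy-4-methoxy-3-methylbenzaldehyde F8. Excess MeMgBr would give the racemic carbinol 3-[2,6-bis(benzyloxy)-4-methoxy-3-methylphenoxy]-2-(1-hydroxyethyl)-5-methoxy-6-methylphenol F9. MnO2 would oxidise this to 1-{6-[2,6-bis(benzyloxy)-4-methoxy-3-methylphenoxy]-2-hydroxy-4-methoxy-3-methylphenyl}ethan-1-one F10. Hydrogenolysis (H2, Pd/C) would give 1-[6-(2,6-dihydroxy-4-methoxy-3-methylphenoxy)-2-hydroxy-4-methoxy-3-methylphenyl]ethan-1-one F11. Acetylation with AcOH and BF3·OEt2 should then occur on the far more electron-rich ring B at C5', its only open carbon, to give 23.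

**Step 2.** Methylation may run on to the C6' hydroxyl or fall short, because after the first alkylation the two ortho hydroxyls are only partly held by the single carbonyl acceptor.

The fallback reverses the logic and removes methyl groups under chelation control. It sets out from 1 and comes back at 4. Exhaustive O-methylation of 1 (Me2SO4, K2CO3, acetone) would give 1,3,5-trimethoxy-2-methylbenzene F12, which is also an article of commerce. Vilsmeier–Haack formylation (POCl3, DMF) would give 2,4,6-trimethoxy-3-methylbenzaldehyde F13. AlCl3 in chlorobenzene at 80 °C should cleave only the two methoxy groups that can chelate to the aldehyde, leaving the para methoxy group, to give 4.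

## Further compounds

F1 | step 8 | 1-methoxy-3-(methoxymethoxy)-2-methylbenzene | COCOc1cccc(OC)c1C
F2 | step 8 | 2-[3-methoxy-5-(methoxymethoxy)-4-methylphenyl]-4,4,5,5-tetramethyl-1,3,2-dioxaborolane | COCOc1cc(B2OC(C)(C)C(C)(C)O2)cc(OC)c1C
F3 | step 8 | 5-bromo-1-methoxy-3-(methoxymethoxy)-2-methylbenzene | COCOc1cc(Br)cc(OC)c1C
F4 | step 8 | 1,3-bis(benzyloxy)-5-methoxy-2-[3-methoxy-5-(methoxymethoxy)-4-methylphenoxy]-4-methylbenzene | COCOc1cc(Oc2c(OCc3ccccc3)c(C)c(OC)cc2OCc2ccccc2)cc(OC)c1C
F5 | step 7 | 1,3-bis(benzyloxy)-2-[(E)-1,2-dichloroethenoxy]-5-methoxy-4-methylbenzene | Cl/C=C(/Cl)Oc1c(OCc2ccccc2)c(C)c(OC)cc1OCc1ccccc1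
F6 | step 7 | 1,3-bis(benzyloxy)-2-(ethynyloxy)-5-methoxy-4-methylbenzene | C#COc1c(OCc2ccccc2)c(C)c(OC)cc1OCc1ccccc1
F7 | step 7 | 3-[2,6-bis(benzyloxy)-4-methoxy-3-methylphenoxy]-4,4-dichlorocyclobut-2-en-1-one | O=C1C=C(Oc2c(OCc3ccccc3)c(C)c(OC)cc2OCc2ccccc2)C1(Cl)Cl
F8 | step 11 | 6-[2,6-bis(benzyloxy)-4-methoxy-3-methylphenoxy]-2-hydroxy-4-methoxy-3-methylbenzaldehyde | COc1cc(Oc2c(OCc3ccccc3)c(C)c(OC)cc2OCc2ccccc2)c(C=O)c(O)c1C
F9 | step 11 | 3-[2,6-bis(benzyloxy)-4-methoxy-3-methylphenoxy]-2-(1-hydroxyethyl)-5-methoxy-6-methylphenol (racemic) | COc1cc(Oc2c(OCc3ccccc3)c(C)c(OC)cc2OCc2ccccc2)c(C(C)O)c(O)c1C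
F10 | step 11 | 1-{6-[2,6-bis(benzyloxy)-4-methoxy-3-methylphenoxy]-2-hydroxy-4-methoxy-3-methylphenyl}ethan-1-one | COc1cc(Oc2c(OCc3ccccc3)c(C)c(OC)cc2OCc2ccccc2)c(C(C)=O)c(O)c1C
F11 | step 11 | 1-[6-(2,6-dihydroxy-4-methoxy-3-methylphenoxy)-2-hydroxy-4-methoxy-3-methylphenyl]ethan-1-one | COc1cc(Oc2c(O)c(C)c(OC)cc2O)c(C(C)=O)c(O)c1C
F12 | step 2 | 1,3,5-trimethoxy-2-methylbenzene | COc1cc(OC)c(C)c(OC)c1
F13 | step 2 | 2,4,6-trimethoxy-3-methylbenzaldehyde | COc1cc(OC)c(C=O)c(OC)c1C
A1 | alternative 1 | methyl 2-[3-(benzyloxy)-5-methoxy-4-methylphenoxy]acetate | COC(=O)COc1cc(OC)c(C)c(OCc2ccccc2)c1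
A2 | alternative 1 | 4-methoxy-3,6-dimethyl-2H-pyran-2-one | COC1=C(C)C(=O)OC(C)=C1
A3 | alternative 1 | 1-{3-[3-(benzyloxy)-5-methoxy-4-methylphenoxy]-2,4-dihydroxy-6-methoxy-5-methylphenyl}ethan-1-one | COc1cc(Oc2c(O)c(C)c(OC)c(C(C)=O)c2O)cc(OCc2ccccc2)c1C
A4 | alternative 2 | 1-(benzyloxy)-5-{[4,4-dimethoxy-3-methyl-2-(trimethylsilyloxy)buta-1,3-dien-1-yl]oxy}-3-methoxy-2-methylbenzene | COC(OC)=C(C)C(O[Si](C)(C)C)=COc1cc(OC)c(C)c(OCc2ccccc2)c1
A5 | alternative 2 | 4-(4,4,5,5-tetramethyl-1,3,2-dioxaborolan-2-yl)but-3-yn-2-one | CC(=O)C#CB1OC(C)(C)C(C)(C)O1
A6 | alternative 2 | 1-{3-[3-(benzyloxy)-5-methoxy-4-methylphenoxy]-4-hydroxy-6-methoxy-5-methyl-2-(4,4,5,5-tetramethyl-1,3,2-dioxaborolan-2-yl)phenyl}ethan-1-one | COc1cc(Oc2c(O)c(C)c(OC)c(C(C)=O)c2B2OC(C)(C)C(C)(C)O2)cc(OCc2ccccc2)c1C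
A7 | alternative 3 | 3-methoxy-2-methyl-1,1-bis(trimethylsilyloxy)buta-1,3-diene | C=C(OC)C(C)=C(O[Si](C)(C)C)O[Si](C)(C)C
A8 | alternative 3 | 4-[2,6-bis(benzyloxy)-4-methoxy-3-methylphenoxy]but-3-yn-2-one | CC(=O)C#COc1c(OCc2ccccc2)c(C)c(OC)cc1OCc1ccccc1
A9 | alternative 3 | 1-{6-[2,6-bis(benzyloxy)-4-methoxy-3-methylphenoxy]-2-hydroxy-4-methoxy-3-methylphenyl}ethan-1-one | COc1cc(Oc2c(OCc3ccccc3)c(C)c(OC)cc2OCc2ccccc2)c(C(C)=O)c(O)c1C
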